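**Plan**

- Locants are those of the target's bicyclo[3.2.1]octane: C1 (OMe bridgehead), C2 (C=O), C3 (CHOMe), C4 (CH2), C5 (allyl bridgehead), C6 (CHMe), C7 (CH-aryl), C8 (CHOH).
- Retrosynthesis: remove H from C3/C4 (enone), then cut C7–aryl and C1–C8 together. The two enol-ether C=C bonds then go back to an ether bridge C7–O–C4. Next C5–allyl and C5–CHO are cut, and finally the (4+3) bonds C1–C7 and C3–C4.
- Enabling feature: C7 (aryl) and C8 (OH) both sit β to the C2 ketone through the C1 bridgehead. This β-aryl-β′-hydroxy ketone is the retron of conjugate arylation followed by aldol addition. Because C1 is a bridgehead, the enone C2(=O)–C1=C7 can exist only in the monocyclic seven-membered ring C1–C7, with C8 as a formyl group on C5.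
- Forward ring order: 8-oxabicyclo[3.2.1]octene by (4+3) cycloaddition, then monocyclic cyclohepta-2,6-dienone, then the cyclopentane C1–C7–C6–C5–C8 and the six-membered ring C1–C2–C3–C4–C5–C8 closed together in the key step.
- Stereochemistry: the absolute configuration comes from a catalytic enantioselective (4+3) cycloaddition. The oxygen bridge relays it to C6 and C5 (exo-face hydroformylation and allylation) and is then removed. C5/C6 control C7, C1 and C8 in the key step and C3 in the final protonation.

Key step: step 7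

Remark on the chemistry: in the oxabicyclic intermediates the two methoxy-bearing carbons are drawn cis-diequatorial, as expected from a compact (4+3) transition state. Both become sp2 in step 6, so any other isomer converges on the same dienone.

**Step 1**
Reactants: 1 3-bromo-1,1-dimethoxypropan-2-one
Product: 2 1,1,3-trimethoxypropan-2-one
Conditions: Ag2O, MeOH, rt, dark
Reagents that add atoms: methanol, CO
Why: Silver(I)-assisted Williamson-type substitution of the primary α-bromo ketone by methanol should give the methoxymethyl ketone while avoiding the epoxy-ether and Favorskii pathways of alkoxide bases; no stereocentre is formed.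

**Step 2**
Reactants: 2 1,1,3-trimethoxypropan-2-one
Product: 3 (Z)-triethyl[(1,3,3-trimethoxyprop-1-en-2-yl)oxy]silane
Conditions: TESOTf, Et3N, Et2O, 0 °C
Reagents that add atoms: triethylsilyl trifluoromethanesulfonate, CC[Si](CC)(CC)OS(=O)(=O)C(F)(F)F
Why: Soft enolisation (silyl enol ether formation) should occur at the less hindered methoxymethyl side and not at the acetal carbon, giving the latent 1,3-dimethoxy-2-siloxyallyl cation; no stereocentre is formed.

**Step 3**
Reactants: 3 (Z)-triethyl[(1,3,3-trimethoxyprop-1-en-2-yl)oxy]silane; 4 3-methylfuran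
Product: 5 (1S,2R,4S,5R)-2,4-dimethoxy-6-methyl-8-oxabicyclo[3.2.1]oct-6-en-3-one
Conditions: chiral arylpyrrolidine squaramide (10 mol%), TESOTf (10 mol%), CH2Cl2, −78 °C
Reagents that add atoms: none
Why: In this catalytic enantioselective (4+3) cycloaddition of an oxyallyl cation with a furan, the silyl triflate ionises the acetal to the symmetric 1,3-dimethoxy-2-siloxyallyl cation, which is held as an ion pair by the chiral squaramide; the more nucleophilic C2 of 3-methylfuran attacks one of its enantiotopic termini and the silyl enol ether end closes on the furan-derived oxocarbenium ion, so the catalyst sets the two bridgeheads (future C4 and C7).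

**Step 4**
Reactants: 5 (1S,2R,4S,5R)-2,4-dimethoxy-6-methyl-8-oxabicyclo[3.2.1]oct-6-en-3-one
Product: 6 (1R,2S,4R,5S,6S,7S)-2,4-dimethoxy-7-methyl-3-oxo-8-oxabicyclo[3.2.1]octane-6-carbaldehyde (6-exo-formyl, 7-endo-methyl)
Conditions: Rh(acac)(CO)2 (1 mol%), P(O-2,4-tBu2C6H3)3 (4 mol%), CO/H2 (1:1, 40 bar), toluene, 70 °C
Reagents that add atoms: carbon monoxide, [C-]#[O+]
Why: Rhodium-catalysed hydroformylation of the strained trisubstituted alkene should add H and CHO syn on the convex exo face with the formyl group on the unsubstituted carbon, so the methyl group (future C6) ends endo and the formyl group (future C5) exo.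

**Step 5**
Reactants: 6 (1R,2S,4R,5S,6S,7S)-2,4-dimethoxy-7-methyl-3-oxo-8-oxabicyclo[3.2.1]octane-6-carbaldehyde
Product: 7 (1R,2S,4R,5S,6R,7S)-2,4-dimethoxy-7-methyl-3-oxo-6-(prop-2-en-1-yl)-8-oxabicyclo[3.2.1]octane-6-carbaldehyde (6-exo-allyl, 6-endo-formyl, 7-endo-methyl)
Conditions: allyl alcohol, Pd(PPh3)4 (3 mol%), Ph2CHNH2 (40 mol%), (PhO)2PO2H (5 mol%), 5 Å MS, toluene, 40 °C; aqueous work-up
Reagents that add atoms: allyl alcohol (prop-2-en-1-ol), C=CCO
Why: Tsuji–Trost α-allylation of the α-branched aldehyde through its enamine should create the quaternary centre (future C5) by attack of the π-allyl palladium electrophile on the exo face, so allyl ends exo and the formyl group endo, cis to the methyl group.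

**Step 6**
Reactants: 7 (1R,2S,4R,5S,6R,7S)-2,4-dimethoxy-7-methyl-3-oxo-6-(prop-2-en-1-yl)-8-oxabicyclo[3.2.1]octane-6-carbaldehyde
Product: 9 (1R,7R)-3,5-dimethoxy-7-methyl-4-oxo-1-(prop-2-en-1-yl)cyclohepta-2,5-diene-1-carbaldehyde, via ring-opened acetoxy enone 8 (not isolated)
Conditions: KOtBu, THF, −78 → 0 °C; Ac2O, 0 °C; DBU, rt
Reagents that add atoms: none
Why: E1cB opening of the β-alkoxy ketone (ether bridge), acetylation of the released alkoxide and a second E1cB elimination should give the cross-conjugated 2,7-dimethoxy dienone; the aldehyde has no α-hydrogen, any aldol addition to it is reversible while the eliminations are not, and the bridgehead and methoxy-bearing stereocentres are erased while C5 and C6 are untouched.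

**Step 7**
Reactants: 9 (1R,7R)-3,5-dimethoxy-7-methyl-4-oxo-1-(prop-2-en-1-yl)cyclohepta-2,5-diene-1-carbaldehyde; 10 (3-hydroxy-4-methoxyphenyl)boronic acid
Product: 12 (1S,5R,6R,7S,8S)-8-hydroxy-7-(3-hydroxy-4-methoxyphenyl)-1,3-dimethoxy-6-methyl-5-(prop-2-en-1-yl)bicyclo[3.2.1]oct-3-en-2-one, via rhodium enolate 11 (not isolated)
Conditions: [Rh(OH)(cod)]2 (3 mol%), 10 (2 equiv), H2O (5 equiv), 1,4-dioxane, 50 °C
Reagents that add atoms: none
Why: Proposed new method: transmetallation of the boronic acid to Rh(I)–OH gives an aryl–rhodium species that inserts the C7=C1 enone bond (Hayashi–Miyaura-type 1,4-addition), forming the C7–aryl bond and an oxa-π-allyl rhodium enolate at C1–C2–O, which adds to the transannular C8 aldehyde before protonolysis. The closest known reaction type is the rhodium-catalysed conjugate arylation–aldol cyclisation of enones tethered to a carbonyl group, here extended to a 2-alkoxy cross-conjugated dienone and a transannular closure. The aldol closes the cyclopentane C1–C7–C6–C5–C8 in a 5-(enolexo)-exo-trig mode, which is at the same time a 6-(enolendo)-exo-trig closure of the cyclohexenone C1–C2–C3–C4–C5–C8, so both rings of the bicyclo[3.2.1]octane arise in one event. At C7 the aryl group is delivered anti to the adjacent C6 methyl group; at C1 the new bond can form only on the ring face that carries the formyl group (cis to methyl); at C8 a closed six-membered transition state with rhodium bridging the enolate and aldehyde oxygens places the hydroxyl group syn to the C2 carbonyl bridge. The step needs C7 over C4 (C4 is flanked by the quaternary C5), 1,4- over 1,2-addition (the aldehyde is neopentyl) and aldol over enolate protonation (intramolecular trap, little water). The free phenol of 10 should be tolerated under these near-neutral conditions, so no protecting group is carried.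

**Step 8**
Reactants: 12 (1S,5R,6R,7S,8S)-8-hydroxy-7-(3-hydroxy-4-methoxyphenyl)-1,3-dimethoxy-6-methyl-5-(prop-2-en-1-yl)bicyclo[3.2.1]oct-3-en-2-one
Product: 13 (1S,3S,5S,6R,7S,8S)-8-hydroxy-7-(3-hydroxy-4-methoxyphenyl)-1,3-dimethoxy-6-methyl-5-(prop-2-en-1-yl)bicyclo[3.2.1]octan-2-one
Conditions: Cu(OAc)2·H2O (5 mol%), 1,2-(Ph2P)2C6H4 (5 mol%), (EtO)2MeSiH, t-BuOH, toluene, 0 °C → rt; NH4F, MeOH
Reagents that add atoms: none
Why: Copper hydride-catalysed 1,4-reduction of the enone should be chemoselective over the terminal alkene and the ketone, and the copper enolate should be protonated by tert-butanol at C3 on the face turned towards the C8 bridge, the other face being shielded by the endo C7 aryl group, which places the C3 methoxy group endo (3S).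

**Compound list**

1 | 3-bromo-1,1-dimethoxypropan-2-one | COC(OC)C(=O)CBr | starting material
2 | 1,1,3-trimethoxypropan-2-one | COCC(=O)C(OC)OC | intermediate
3 | (Z)-triethyl[(1,3,3-trimethoxyprop-1-en-2-yl)oxy]silane | CO/C=C(\O[Si](CC)(CC)CC)C(OC)OC | intermediate
4 | 3-methylfuran | Cc1ccoc1 | starting material
5 | (1S,2R,4S,5R)-2,4-dimethoxy-6-methyl-8-oxabicyclo[3.2.1]oct-6-en-3-one | CO[C@@H]1C(=O)[C@H](OC)[C@@H]2C=C(C)[C@H]1O2 | intermediate
6 | (1R,2S,4R,5S,6S,7S)-2,4-dimethoxy-7-methyl-3-oxo-8-oxabicyclo[3.2.1]octane-6-carbaldehyde | CO[C@@H]1C(=O)[C@H](OC)[C@@H]2[C@@H](C=O)[C@H](C)[C@H]1O2 | intermediate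
7 | (1R,2S,4R,5S,6R,7S)-2,4-dimethoxy-7-methyl-3-oxo-6-(prop-2-en-1-yl)-8-oxabicyclo[3.2.1]octane-6-carbaldehyde | CO[C@@H]1C(=O)[C@H](OC)[C@@H]2[C@](CC=C)(C=O)[C@H](C)[C@H]1O2 | intermediate
8 | (1R,2S,3R,7R)-2-(acetyloxy)-3,5-dimethoxy-7-methyl-4-oxo-1-(prop-2-en-1-yl)cyclohept-5-ene-1-carbaldehyde (drawn for opening towards C7 first; the regioisomeric opening converges on 9) | C=CC[C@]1(C=O)[C@H](OC(C)=O)[C@@H](OC)C(=O)C(OC)=C[C@H]1C | intermediate
9 | (1R,7R)-3,5-dimethoxy-7-methyl-4-oxo-1-(prop-2-en-1-yl)cyclohepta-2,5-diene-1-carbaldehyde | C=CC[C@]1(C=O)C=C(OC)C(=O)C(OC)=C[C@H]1C | intermediate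
10 | (3-hydroxy-4-methoxyphenyl)boronic acid | COc1ccc(cc1O)B(O)O | starting material
11 | rhodium(I) O-enolate of the C7 aryl adduct (ancillary diene ligand omitted) | C=CC[C@]1(C=O)C=C(OC)C(O[Rh])=C(OC)[C@H](c2ccc(OC)c(O)c2)[C@H]1C | intermediate
12 | (1S,5R,6R,7S,8S)-8-hydroxy-7-(3-hydroxy-4-methoxyphenyl)-1,3-dimethoxy-6-methyl-5-(prop-2-en-1-yl)bicyclo[3.2.1]oct-3-en-2-one | C=CC[C@]12C=C(OC)C(=O)[C@](OC)([C@H](c3ccc(OC)c(O)c3)[C@H]1C)[C@H]2O | intermediate
13 | (1S,3S,5S,6R,7S,8S)-8-hydroxy-7-(3-hydroxy-4-methoxyphenyl)-1,3-dimethoxy-6-methyl-5-(prop-2-en-1-yl)bicyclo[3.2.1]octan-2-one | C=CC[C@]12C[C@H](OC)C(=O)[C@](OC)([C@H](c3ccc(OC)c(O)c3)[C@H]1C)[C@H]2O | target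

Total step count: 8. Longest linear sequence: 8 steps.

**Steps most likely to fail**

1. Step 7 (Proposed new method). The electron-rich 2-methoxy enone may insert into aryl–rhodium too slowly, so that protodeboronation, arylation at C4, protonation of the enolate before the aldol, or 1,2-arylation of the aldehyde take over. The fallback uses known chemistry, sets out from 9 and returns at 12.
   - The aldehyde of 9 would be protected with ethylene glycol and PPTS to give (4R,5R)-5-(1,3-dioxolan-2-yl)-2,7-dimethoxy-4-methyl-5-(prop-2-en-1-yl)cyclohepta-2,6-dien-1-one F1.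
   - The lithium diarylcuprate made from commercial (5-bromo-2-methoxyphenoxy)(tert-butyl)dimethylsilane would add at C7 anti to the methyl group. Work-up with dilute HCl in THF would also hydrolyse the dioxolane and give (1R,6S,7R)-6-[3-(tert-butyldimethylsilyloxy)-4-methoxyphenyl]-3,5-dimethoxy-7-methyl-4-oxo-1-(prop-2-en-1-yl)cyclohept-2-ene-1-carbaldehyde F2, as a mixture of epimers at the methoxy-bearing C5 of this name.
   - Soft enolisation with MgBr2·OEt2 and i-Pr2NEt would effect the chelate-controlled transannular aldol to (1S,5R,6R,7S,8S)-7-[3-(tert-butyldimethylsilyloxy)-4-methoxyphenyl]-8-hydroxy-1,3-dimethoxy-6-methyl-5-(prop-2-en-1-yl)bicyclo[3.2.1]oct-3-en-2-one F3.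
   - TBAF buffered with AcOH would then release 12.

2. Step 3. Enantio-induction may be insufficient, because the cation is symmetric and the selectivity rests on ion pairing plus the preference of furan C2 over C5 for the first bond; Friedel–Crafts alkylation without ring closure is a further loss. The fallback sets out from 3 and 4 and returns at 6.
   - The cycloaddition would be run with TESOTf alone to give (±)-2,4-dimethoxy-6-methyl-8-oxabicyclo[3.2.1]oct-6-en-3-one F4.
   - Hydroformylation as in step 4 would give (±)-2,4-dimethoxy-7-methyl-3-oxo-8-oxabicyclo[3.2.1]octane-6-carbaldehyde F5.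
   - Condensation with (1S,2S)-N,N′-dimethyl-1,2-diphenylethane-1,2-diamine would give two diastereomeric aminals. The one derived from 6, (1R,2S,4R,5S,6R,7S)-6-[(4S,5S)-1,3-dimethyl-4,5-diphenylimidazolidin-2-yl]-2,4-dimethoxy-7-methyl-8-oxabicyclo[3.2.1]octan-3-one F6, would be separated by chromatography and hydrolysed with dilute aqueous acid to return 6.

3. Step 8. Protonation of the enolate may occur with poor facial selectivity, C3 may epimerise afterwards, or the ketone may be over-reduced. The fallback sets out from 12 and returns at 13 without any new compound: an ene-reductase of the Old Yellow Enzyme family, with NADPH recycled by glucose dehydrogenase and glucose, would be screened for anti addition of hydride to C4 and a proton to the C8-side face of C3 under neutral aqueous conditions that leave the terminal alkene and the β-hydroxy ketone untouched.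

**Further compounds**

F1 | step 7 | (4R,5R)-5-(1,3-dioxolan-2-yl)-2,7-dimethoxy-4-methyl-5-(prop-2-en-1-yl)cyclohepta-2,6-dien-1-one | C=CC[C@]1(C2OCCO2)C=C(OC)C(=O)C(OC)=C[C@H]1C
F2 | step 7 | (1R,6S,7R)-6-[3-(tert-butyldimethylsilyloxy)-4-methoxyphenyl]-3,5-dimethoxy-7-methyl-4-oxo-1-(prop-2-en-1-yl)cyclohept-2-ene-1-carbaldehyde (C5 epimers) | C=CC[C@]1(C=O)C=C(OC)C(=O)C(OC)[C@H](c2ccc(OC)c(O[Si](C)(C)C(C)(C)C)c2)[C@H]1C
F3 | step 7 | (1S,5R,6R,7S,8S)-7-[3-(tert-butyldimethylsilyloxy)-4-methoxyphenyl]-8-hydroxy-1,3-dimethoxy-6-methyl-5-(prop-2-en-1-yl)bicyclo[3.2.1]oct-3-en-2-one | C=CC[C@]12C=C(OC)C(=O)[C@](OC)([C@H](c3ccc(OC)c(O[Si](C)(C)C(C)(C)C)c3)[C@H]1C)[C@H]2O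
F4 | step 3 | (±)-2,4-dimethoxy-6-methyl-8-oxabicyclo[3.2.1]oct-6-en-3-one (racemate, relative configuration as in 5) | COC1C(=O)C(OC)C2C=C(C)C1O2
F5 | step 3 | (±)-2,4-dimethoxy-7-methyl-3-oxo-8-oxabicyclo[3.2.1]octane-6-carbaldehyde (racemate, relative configuration as in 6) | COC1C(=O)C(OC)C2C(C=O)C(C)C1O2
F6 | step 3 | (1R,2S,4R,5S,6R,7S)-6-[(4S,5S)-1,3-dimethyl-4,5-diphenylimidazolidin-2-yl]-2,4-dimethoxy-7-methyl-8-oxabicyclo[3.2.1]octan-3-one | CO[C@@H]1C(=O)[C@H](OC)[C@@H]2[C@@H](C3N(C)[C@@H](c4ccccc4)[C@H](c4ccccc4)N3C)[C@H](C)[C@H]1O2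
F0 | step 8 | none | none
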